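The cyclohexane is cut at C1–C2 and C3–C4 (C1 = CHOH, C3 = CMeCl, C4 = CHBr, C6 = CH bearing the pyran). These bonds are made in one pot by a Michael/Wittig annulation: the nitronate of a γ-nitro aldehyde carrying the finished bromo-acetoxy tetrahydropyran adds to isopropenyltriphenylphosphonium bromide (C1–C2), and the ylide so formed closes onto the aldehyde (C3=C4). The step exploits the 1,4-relationship of C1 and C4 across the carbocycle: nitro at C1 is a latent carbinol (Nef, hydride), and the C3=C4 alkene is the latent trans bromochloride, installed through a cis-diol cyclic sulfate. Pyran stereocentres come from asymmetric epoxidation, C6 from an organocatalytic nitromethane addition.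

Key step: step 11

Remark on numbering: cyclohexane C1 = CHOH, C2 = CH2, C3 = C(CH3)Cl, C4 = CHBr, C5 = CH2, C6 = CH attached to pyran C2; pyran O1, C2 (quaternary), C3 (OAc), C5 (Br), C6 (CMe2).
Remark on the chemistry: the nitro-bearing carbon of 19 is expected as a mixture of epimers; the trans isomer is drawn, and this centre is removed in step 12.

Step 1
Reactants: 1 5-bromo-2-methylpent-2-ene; 2 triphenylphosphine
Product: 3 (4-methylpent-3-en-1-yl)triphenylphosphonium bromide
Conditions: MeCN, reflux
Reagents that add atoms: none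
Why: Phosphonium salt formation by SN2 quaternisation of the phosphine with a primary bromide; no stereocentre is formed.

Step 2
Reactants: 3 (4-methylpent-3-en-1-yl)triphenylphosphonium bromide; 4 1-[(tert-butyldimethylsilyl)oxy]propan-2-one
Product: 6 (Z)-tert-butyl[(2,6-dimethylhepta-2,5-dien-1-yl)oxy]dimethylsilane, via phosphonium ylide 5 (not isolated)
Conditions: KHMDS, THF, −78 °C; then 4, −78 °C → rt
Reagents that add atoms: none
Why: Wittig olefination; an unstabilised ylide and an α-silyloxy ketone under salt-free conditions should give the Z-trisubstituted alkene, with the oxymethyl group cis to the alkyl chain.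

Step 3
Reactants: 6 (Z)-silyl ether
Product: 7 (Z)-2,6-dimethylhepta-2,5-dien-1-ol
Conditions: TBAF, THF, 0 °C → rt
Reagents that add atoms: none
Why: Fluoride-mediated cleavage of the silyl ether (desilylation); the alkene geometry is untouched.

Step 4
Reactants: 7 (Z)-2,6-dimethylhepta-2,5-dien-1-ol
Product: 8 [(2S,3R)-2-methyl-3-(3-methylbut-2-en-1-yl)oxiran-2-yl]methanol
Conditions: Ti(OiPr)4 (cat.), L-(+)-diethyl tartrate (cat.), t-BuOOH, 4 Å MS, CH2Cl2, −20 °C
Reagents that add atoms: tert-butyl hydroperoxide, CC(C)(C)OO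
Why: Sharpless asymmetric epoxidation; only the allylic alkene is epoxidised because only the allylic alcohol binds titanium, and the L-(+)-tartrate ligand sets both epoxide centres as (2S,3R).

Step 5
Reactants: 8 epoxy alcohol
Product: 9 (2S,3S)-1,2-dihydroxy-2,6-dimethylhept-5-en-3-yl acetate
Conditions: Ti(OiPr)4, AcOH, CH2Cl2, rt
Reagents that add atoms: acetic acid, CC(=O)O
Why: Titanium-assisted regioselective opening of a 2,3-epoxy alcohol at C3 by the carboxylic acid (SN2, inversion); this sets the acetoxy-bearing centre (pyran C3) and leaves the tertiary C–O (future ring oxygen) with retained configuration.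

Step 6
Reactants: 9 diol acetate
Product: 10 (2S,3S,5S)-5-bromo-2-(hydroxymethyl)-2,6,6-trimethyloxan-3-yl acetate
Conditions: 2,4,4,6-tetrabromocyclohexa-2,5-dienone, MeNO2, 0 °C → rt
Reagents that add atoms: 2,4,4,6-tetrabromocyclohexa-2,5-dienone, O=C1C(Br)=CC(Br)(Br)C=C1Br
Why: Bromoetherification (bromonium formation on the trisubstituted alkene and 6-endo, Markovnikov capture by the tertiary hydroxyl); a chair transition state with equatorial bromine and axial acetoxy (gauche to the forming ring oxygen, anti to the axial C2 methyl) should place Br trans to OAc and so set pyran C5.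

Step 7
Reactants: 10 bromo-tetrahydropyran alcohol
Product: 11 (2R,3S,5S)-5-bromo-2-formyl-2,6,6-trimethyloxan-3-yl acetate
Conditions: Dess–Martin periodinane, NaHCO3, CH2Cl2, rt
Reagents that add atoms: none
Why: Hypervalent-iodine oxidation of the primary alcohol to the aldehyde; the α-carbon is quaternary, so no centre can epimerise.

Step 8
Reactants: 11 aldehyde; 12 (triphenylphosphoranylidene)acetaldehyde
Product: 13 (2S,3S,5S)-5-bromo-2,6,6-trimethyl-2-[(E)-3-oxoprop-1-en-1-yl]oxan-3-yl acetate
Conditions: toluene, 80 °C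
Reagents that add atoms: none
Why: Wittig olefination with a stabilised ylide, which should give the E-enal.

Step 9
Reactants: 13 enal; 14 nitromethane
Product: 15 (2S,3S,5S)-5-bromo-2,6,6-trimethyl-2-[(2S)-1-nitro-4-oxobutan-2-yl]oxan-3-yl acetate
Conditions: (R)-α,α-diphenylprolinol trimethylsilyl ether (20 mol%), PhCO2H (20 mol%), MeOH, rt
Reagents that add atoms: none
Why: Iminium-catalysed asymmetric Michael addition of nitromethane; the diphenyl(silyloxy)methyl group shields one face of the E-iminium ion, so the catalyst enantiomer is chosen to deliver the nucleophile to the face that gives the (S) centre (cyclohexane C6).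

Step 10
Reactants: 16 2-bromopropene; 2 triphenylphosphine
Product: 17 (prop-1-en-2-yl)triphenylphosphonium bromide
Conditions: Pd(PPh3)4 (cat.), toluene, reflux
Reagents that add atoms: none
Why: Palladium-catalysed C–P coupling (oxidative addition of the alkenyl bromide to zerovalent palladium, reductive elimination of the alkenylphosphonium salt); no stereocentre is formed.

Step 11
Reactants: 15 γ-nitro aldehyde; 17 (prop-1-en-2-yl)triphenylphosphonium bromide
Product: 19 (2S,3S,5S)-5-bromo-2,6,6-trimethyl-2-[(1S,6S)-4-methyl-6-nitrocyclohex-3-en-1-yl]oxan-3-yl acetate, via phosphonium nitronate betaine 18 (not isolated)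
Conditions: K2CO3, 18-crown-6 (cat.), MeCN, 0 °C → 50 °C
Reagents that add atoms: none
Why: The primary nitronate of 15 adds in a Michael reaction to the CH2 terminus of the vinylphosphonium salt (C1–C2 bond), giving betaine 18; proton transfer from the phosphorus-bearing carbon to the nitronate unmasks an unstabilised ylide, whose intramolecular Wittig reaction with the aldehyde forms C3=C4 and closes the ring (6-exo-trig attack on the carbonyl, then collapse of the oxaphosphetane). This is the vinylphosphonium Michael/Wittig annulation, closely related to the nitronate Michael/Horner–Wadsworth–Emmons cyclohexene annulation with vinylphosphonates. No stereocentre of the target is created: C6 comes from step 9 and is α to neither the nitro nor the carbonyl group, and the nitro-bearing C1 is turned into a carbonyl in step 12. Regiochemistry is fixed by polarity, since the nitronate can only attack the unsubstituted alkene carbon and the ylide carbon is the methyl-bearing one, so the methyl group ends on C3. The selectivity needed is C-alkylation and Wittig closure in preference to aldol or Henry self-condensation; the high electrophilicity of the phosphonium salt, the mild carbonate base and the irreversible loss of triphenylphosphine oxide should secure it.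

Step 12
Reactants: 19 nitrocyclohexene
Product: 21 (2S,3S,5S)-5-bromo-2,6,6-trimethyl-2-[(1R)-4-methyl-2-oxocyclohex-4-en-1-yl]oxan-3-yl acetate, via potassium nitronate 20 (not isolated)
Conditions: t-BuOK, THF, 0 °C; then aq. TiCl3, NH4OAc, 0 °C → rt
Reagents that add atoms: water, O
Why: Reductive Nef reaction (the nitronate is reduced by TiCl3 to the imine, which hydrolyses to the ketone); the buffered medium should avoid conjugation of the β,γ-alkene and epimerisation at C6, and the ketone is reduced without delay.

Step 13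
Reactants: 21 β,γ-unsaturated ketone
Product: 22 (2S,3S,5S)-5-bromo-2-[(1S,2R)-2-hydroxy-4-methylcyclohex-4-en-1-yl]-2,6,6-trimethyloxan-3-yl acetate
Conditions: L-selectride, THF, −78 °C; then H2O
Reagents that add atoms: none
Why: Hydride reduction with a bulky trialkylborohydride; equatorial attack on the ketone with its equatorial α-substituent should give the axial alcohol, cis to the pyranyl group (C1).

Step 14
Reactants: 22 homoallylic alcohol
Product: 23 (2S,3S,5S)-5-bromo-2-[(1S,2R)-2-[(tert-butyldimethylsilyl)oxy]-4-methylcyclohex-4-en-1-yl]-2,6,6-trimethyloxan-3-yl acetate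
Conditions: TBSOTf, 2,6-lutidine, CH2Cl2, −78 → 0 °C
Reagents that add atoms: tert-butyldimethylsilyl trifluoromethanesulfonate, CC(C)(C)[Si](C)(C)OS(=O)(=O)C(F)(F)F
Why: Silyl ether formation (O-silylation) of the hindered axial alcohol with the reactive triflate; no stereocentre is affected.

Step 15
Reactants: 23 silyl ether
Product: 24 (2S,3S,5S)-5-bromo-2-[(1S,2R,4R,5S)-2-[(tert-butyldimethylsilyl)oxy]-4,5-dihydroxy-4-methylcyclohexyl]-2,6,6-trimethyloxan-3-yl acetate
Conditions: OsO4 (cat.), NMO, acetone/H2O, rt
Reagents that add atoms: N-methylmorpholine N-oxide, C[N+]1([O-])CCOCC1; water, O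
Why: Upjohn dihydroxylation (syn addition); OsO4 should attack the C3=C4 face opposite the axial silyloxy group on C1, giving the cis-diol with the secondary C4–O axial and the tertiary C3–O equatorial.

Step 16
Reactants: 24 cis-diol
Product: 26 cyclic sulfate of diol 24, via cyclic sulfite 25 (not isolated)
Conditions: SOCl2, Et3N, CH2Cl2, 0 °C; then RuCl3 (cat.), NaIO4, MeCN/CCl4/H2O, 0 °C
Reagents that add atoms: thionyl chloride, O=S(Cl)Cl; sodium periodate, [Na+].[O-]I(=O)(=O)=O
Why: Cyclic sulfite formation and ruthenium-catalysed oxidation to the cyclic sulfate; only the cis-1,2-diol can form the five-membered ring, and no C–O bond is broken.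

Step 17
Reactants: 26 cyclic sulfate
Product: 29 (2S,3S,5S)-5-bromo-2-[(1S,2R,4R,5R)-5-bromo-4-chloro-2-hydroxy-4-methylcyclohexyl]-2,6,6-trimethyloxan-3-yl acetate (CNP0166766.1), via lithium bromo sulfate 27 (not isolated), via silyl-protected target 28 (not isolated)
Conditions: LiBr, THF, rt; then HCl (4 M in dioxane), CH2Cl2, −20 → 0 °C; then HF·pyridine, THF, rt
Reagents that add atoms: lithium bromide, [Li+].[Br-]; hydrogen chloride, Cl
Why: Cyclic sulfate opening (SN2) by bromide at the secondary carbon, whose axial C–O bond is displaced with inversion to give the equatorial C4 bromide cis to the pyranyl group, then SN1 ionisation of the tertiary sulfate in HCl with chloride capture anti to the neighbouring bromine and to the syn-axial silyloxy group (net retention at C3, chlorine equatorial), then fluoride-mediated silyl ether cleavage.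

Compound list
1 | 5-bromo-2-methylpent-2-ene | CC(C)=CCCBr | starting material
2 | triphenylphosphine | c1ccc(cc1)P(c1ccccc1)c1ccccc1 | starting material
3 | (4-methylpent-3-en-1-yl)triphenylphosphonium bromide | CC(C)=CCC[P+](c1ccccc1)(c1ccccc1)c1ccccc1.[Br-] | intermediate
4 | 1-[(tert-butyldimethylsilyl)oxy]propan-2-one | CC(=O)CO[Si](C)(C)C(C)(C)C | starting material
5 | (4-methylpent-3-en-1-ylidene)triphenylphosphorane (ylide) | CC(C)=CCC=P(c1ccccc1)(c1ccccc1)c1ccccc1 | intermediate
6 | (Z)-tert-butyl[(2,6-dimethylhepta-2,5-dien-1-yl)oxy]dimethylsilane | CC(C)(C)[Si](C)(C)OC/C(C)=C\CC=C(C)C | intermediate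
7 | (Z)-2,6-dimethylhepta-2,5-dien-1-ol | OC/C(C)=C\CC=C(C)C | intermediate
8 | [(2S,3R)-2-methyl-3-(3-methylbut-2-en-1-yl)oxiran-2-yl]methanol | OC[C@]1(C)O[C@@H]1CC=C(C)C | intermediate
9 | (2S,3S)-1,2-dihydroxy-2,6-dimethylhept-5-en-3-yl acetate | CC(=O)O[C@@H](CC=C(C)C)[C@@](C)(O)CO | intermediate
10 | (2S,3S,5S)-5-bromo-2-(hydroxymethyl)-2,6,6-trimethyloxan-3-yl acetate | CC(=O)O[C@H]1C[C@H](Br)C(C)(C)O[C@@]1(C)CO | intermediate
11 | (2R,3S,5S)-5-bromo-2-formyl-2,6,6-trimethyloxan-3-yl acetate | CC(=O)O[C@H]1C[C@H](Br)C(C)(C)O[C@@]1(C)C=O | intermediate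
12 | (triphenylphosphoranylidene)acetaldehyde | O=CC=P(c1ccccc1)(c1ccccc1)c1ccccc1 | starting material
13 | (2S,3S,5S)-5-bromo-2,6,6-trimethyl-2-[(E)-3-oxoprop-1-en-1-yl]oxan-3-yl acetate | CC(=O)O[C@H]1C[C@H](Br)C(C)(C)O[C@@]1(C)/C=C/C=O | intermediate
14 | nitromethane | C[N+](=O)[O-] | starting material
15 | (2S,3S,5S)-5-bromo-2,6,6-trimethyl-2-[(2S)-1-nitro-4-oxobutan-2-yl]oxan-3-yl acetate | CC(=O)O[C@H]1C[C@H](Br)C(C)(C)O[C@@]1(C)[C@H](C[N+](=O)[O-])CC=O | intermediate
16 | 2-bromopropene | CC(Br)=C | starting material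
17 | (prop-1-en-2-yl)triphenylphosphonium bromide | CC(=C)[P+](c1ccccc1)(c1ccccc1)c1ccccc1.[Br-] | intermediate
18 | phosphonium nitronate betaine (Michael adduct of the nitronate of 15 to 17; phosphorus-bearing carbon unassigned) | CC(=O)O[C@H]1C[C@H](Br)C(C)(C)O[C@@]1(C)[C@H](C(CC(C)[P+](c1ccccc1)(c1ccccc1)c1ccccc1)=[N+]([O-])[O-])CC=O | intermediate
19 | (2S,3S,5S)-5-bromo-2,6,6-trimethyl-2-[(1S,6S)-4-methyl-6-nitrocyclohex-3-en-1-yl]oxan-3-yl acetate (trans isomer drawn) | CC(=O)O[C@H]1C[C@H](Br)C(C)(C)O[C@@]1(C)[C@H]1CC=C(C)C[C@@H]1[N+](=O)[O-] | intermediate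
20 | potassium nitronate of 19 | CC(=O)O[C@H]1C[C@H](Br)C(C)(C)O[C@@]1(C)[C@H]1CC=C(C)CC1=[N+]([O-])[O-].[K+] | intermediate
21 | (2S,3S,5S)-5-bromo-2,6,6-trimethyl-2-[(1R)-4-methyl-2-oxocyclohex-4-en-1-yl]oxan-3-yl acetate | CC(=O)O[C@H]1C[C@H](Br)C(C)(C)O[C@@]1(C)[C@H]1CC=C(C)CC1=O | intermediate
22 | (2S,3S,5S)-5-bromo-2-[(1S,2R)-2-hydroxy-4-methylcyclohex-4-en-1-yl]-2,6,6-trimethyloxan-3-yl acetate | CC(=O)O[C@H]1C[C@H](Br)C(C)(C)O[C@@]1(C)[C@H]1CC=C(C)C[C@H]1O | intermediate
23 | (2S,3S,5S)-5-bromo-2-[(1S,2R)-2-[(tert-butyldimethylsilyl)oxy]-4-methylcyclohex-4-en-1-yl]-2,6,6-trimethyloxan-3-yl acetate | CC(=O)O[C@H]1C[C@H](Br)C(C)(C)O[C@@]1(C)[C@H]1CC=C(C)C[C@H]1O[Si](C)(C)C(C)(C)C | intermediate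
24 | (2S,3S,5S)-5-bromo-2-[(1S,2R,4R,5S)-2-[(tert-butyldimethylsilyl)oxy]-4,5-dihydroxy-4-methylcyclohexyl]-2,6,6-trimethyloxan-3-yl acetate | CC(=O)O[C@H]1C[C@H](Br)C(C)(C)O[C@@]1(C)[C@H]1C[C@H](O)[C@](C)(O)C[C@H]1O[Si](C)(C)C(C)(C)C | intermediate
25 | cyclic sulfite of diol 24 (sulfur configuration unassigned) | CC(=O)O[C@H]1C[C@H](Br)C(C)(C)O[C@@]1(C)[C@H]1C[C@@H]2OS(=O)O[C@]2(C)C[C@H]1O[Si](C)(C)C(C)(C)C | intermediate
26 | cyclic sulfate of diol 24 | CC(=O)O[C@H]1C[C@H](Br)C(C)(C)O[C@@]1(C)[C@H]1C[C@@H]2OS(=O)(=O)O[C@]2(C)C[C@H]1O[Si](C)(C)C(C)(C)C | intermediate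
27 | lithium (1R,2R,4S,5R)-2-bromo-1-methyl-cyclohexyl sulfate carrying the 5-silyloxy and 4-pyranyl groups (bromo sulfate) | CC(=O)O[C@H]1C[C@H](Br)C(C)(C)O[C@@]1(C)[C@H]1C[C@@H](Br)[C@](C)(OS(=O)(=O)[O-])C[C@H]1O[Si](C)(C)C(C)(C)C.[Li+] | intermediate
28 | (2S,3S,5S)-5-bromo-2-[(1S,2R,4R,5R)-5-bromo-2-[(tert-butyldimethylsilyl)oxy]-4-chloro-4-methylcyclohexyl]-2,6,6-trimethyloxan-3-yl acetate | CC(=O)O[C@H]1C[C@H](Br)C(C)(C)O[C@@]1(C)[C@H]1C[C@@H](Br)[C@](C)(Cl)C[C@H]1O[Si](C)(C)C(C)(C)C | intermediate
29 | (2S,3S,5S)-5-bromo-2-[(1S,2R,4R,5R)-5-bromo-4-chloro-2-hydroxy-4-methylcyclohexyl]-2,6,6-trimethyloxan-3-yl acetate (CNP0166766.1) | CC(=O)O[C@H]1C[C@H](Br)C(C)(C)O[C@@]1(C)[C@H]1C[C@@H](Br)[C@](C)(Cl)C[C@H]1O | target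

Total step count: 17. Longest linear sequence: 16 steps (steps 1–9 and 11–17; step 10 is a one-step branch).

Steps most likely to fail

Step 11. The ylide may form too slowly from betaine 18 because the nitronate is a weak internal base, so retro-Michael cleavage or aldol self-condensation of the aldehyde could take over. The fallback builds the same ring by stepwise known chemistry and sets out from 15. Palladium-catalysed Tsuji–Trost C-allylation of its nitronate with 2-methylallyl methyl carbonate (Pd(PPh3)4, THF) would give the C-allylated nitro aldehyde F1. Wittig methylenation of the aldehyde with an excess of methylenetriphenylphosphorane would give the diene F2. Ring-closing metathesis with the second-generation Grubbs catalyst would then form C3=C4 and return to the route at 19.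

Step 17. After ionisation of the tertiary sulfate, chloride may attack the secondary carbon of a bridged bromonium ion (1,2-migration of bromine), or the cation may lose a proton, instead of undergoing substitution with retention. The fallback sets out from 26. Bromide opening followed by mild hydrolysis of the sulfate ester (catalytic H2SO4, water, THF) would give the isolated bromohydrin F3. Its tertiary alcohol would be converted into the chloride by front-side delivery from the chlorosulfite (thionyl chloride with catalytic TiCl4, no base), which comes back to the route at 28; desilylation then gives 29.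

Step 6. The bromonium ion may be captured in the 5-exo mode, or formed on the wrong alkene face, because the hydroxymethyl and methyl groups on the carbinol carbon differ little in size. The fallback locks the chair and sets out from 9. Methanolysis of the acetate (K2CO3, MeOH) would give the triol F4, and benzaldehyde dimethyl acetal with acid would give the six-membered benzylidene acetal F5 across the primary and secondary hydroxyls. In the cis-fused transition state the dioxane ring can only carry the alkenyl-bearing carbon equatorially, which fixes the chair with the C3 oxygen axial. Bromoetherification of F5 would therefore give the bicyclic bromide F6 with the desired C5 configuration. Acidic hydrolysis of the acetal would give the diol F7, selective TEMPO/PhI(OAc)2 oxidation of the primary alcohol would give the hydroxy aldehyde F8, and acetylation (Ac2O, DMAP) would return to the route at 11.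

Further compounds
F1 | step 11 | (2S,3S,5S)-5-bromo-2,6,6-trimethyl-2-[(2S)-5-methyl-3-nitro-1-oxohex-5-en-... C-allylated nitro aldehyde (nitro-bearing carbon unassigned) | CC(=O)O[C@H]1C[C@H](Br)C(C)(C)O[C@@]1(C)[C@H](C(CC(C)=C)[N+](=O)[O-])CC=O
F2 | step 11 | nitro diene from methylenation of F1 (nitro-bearing carbon unassigned) | CC(=O)O[C@H]1C[C@H](Br)C(C)(C)O[C@@]1(C)[C@H](C(CC(C)=C)[N+](=O)[O-])CC=C
F3 | step 17 | silyl-protected bromohydrin (C4 bromide, C3 tertiary alcohol) | CC(=O)O[C@H]1C[C@H](Br)C(C)(C)O[C@@]1(C)[C@H]1C[C@@H](Br)[C@](C)(O)C[C@H]1O[Si](C)(C)C(C)(C)C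
F4 | step 6 | (2S,3S)-2,6-dimethylhept-5-ene-1,2,3-triol | O[C@@H](CC=C(C)C)[C@@](C)(O)CO
F5 | step 6 | 1,3-O-benzylidene acetal of F4 (acetal carbon unassigned, phenyl equatorial expected) | C1(c2ccccc2)O[C@@H](CC=C(C)C)[C@@](C)(O)CO1
F6 | step 6 | benzylidene-bridged bromo-tetrahydropyran (acetal carbon unassigned) | C1(c2ccccc2)O[C@H]2C[C@H](Br)C(C)(C)O[C@@]2(C)CO1
F7 | step 6 | (2S,3S,5S)-5-bromo-2-(hydroxymethyl)-2,6,6-trimethyloxan-3-ol | O[C@H]1C[C@H](Br)C(C)(C)O[C@@]1(C)CO
F8 | step 6 | (2R,3S,5S)-5-bromo-3-hydroxy-2,6,6-trimethyloxane-2-carbaldehyde | O[C@H]1C[C@H](Br)C(C)(C)O[C@@]1(C)C=O
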